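Ring A of the target (C1 bearing the CH2OH carbon C7, C2 bearing the methylene C8 to ring B, C3–OH, C4–OH, C5–Br, C6–H) has two carbon substituents on adjacent atoms next to the C3 oxygen. The plan disconnects both C1–C7 and C2–C8 to a C1–C2 aryne polarised by a C3 methoxy group. One fluoride-triggered operation joins this aryne, tert-butyl isocyanide (C7) and 3-bromo-4-methoxybenzaldehyde (C8 plus ring B) and closes a cyclic imidate. The aryne precursor is an ortho-silyl aryl triflate that already carries the C5 bromine and both oxygens as methyl ethers. Hydrolysis, ionic hydrogenation, borane reduction and demethylation finish the synthesis.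

Key step: step 6

Remark on the chemistry: the carbon created as a stereocentre in step 6 is formed as a racemate and becomes CH2 in step 8, and the C=N geometry of the imidate is left unspecified because hydrolysis removes it; the target itself has no stereocentre.

Step 1
Reactants: 1 2,3-dimethoxyphenol
Product: 2 2,3-dimethoxyphenyl N-isopropylcarbamate
Conditions: i-PrNCO, Et3N (cat.), CH2Cl2, rt
Reagents that add atoms: isopropyl isocyanate, CC(C)N=C=O
Why: Amine-catalysed addition of the phenol O–H across the isocyanate (O-carbamoylation) should install an N-H carbamate that directs metalation and can later be removed under mild base.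

Step 2
Reactants: 2 2,3-dimethoxyphenyl N-isopropylcarbamate
Product: 6 2,3-dimethoxy-6-(trimethylsilyl)phenyl N-isopropylcarbamate, via N-silylated carbamate 3 (not isolated), via ortho-lithiated carbamate 4 (not isolated), via doubly silylated carbamate 5 (not isolated)
Conditions: TMEDA, TBSOTf, Et2O, 0 °C to rt; then TMEDA, n-BuLi, −78 °C; TMSCl, −78 °C to rt; aq NaHSO4 work-up
Reagents that add atoms: chlorotrimethylsilane, C[Si](C)(C)Cl; tert-butyldimethylsilyl trifluoromethanesulfonate, CC(C)(C)[Si](C)(C)OS(=O)(=O)C(F)(F)F (silyl group present only in 3, 4 and 5); n-butyllithium, [Li]CCCC (lithium present only in 4)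
Why: After in situ N-silylation the carbamate directs lithiation (directed ortho-metalation) to C6, the only position next to it that carries hydrogen, the aryllithium is trapped by TMSCl, and the N–Si bond is hydrolysed in the acidic work-up.

Step 3
Reactants: 6 2,3-dimethoxy-6-(trimethylsilyl)phenyl N-isopropylcarbamate
Product: 7 2,3-dimethoxy-6-(trimethylsilyl)phenol
Conditions: DBU, Et2NH, MeCN, 40 °C
Reagents that add atoms: none
Why: Base-induced E1cB fragmentation of the N-H carbamate should release the phenoxide and isopropyl isocyanate, which diethylamine traps as a urea, under conditions mild enough to leave the aryl–silicon bond intact.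

Step 4
Reactants: 7 2,3-dimethoxy-6-(trimethylsilyl)phenol
Product: 8 4-bromo-2,3-dimethoxy-6-(trimethylsilyl)phenol
Conditions: NBS (1.0 equiv), MeCN, −20 to 0 °C, dark
Reagents that add atoms: N-bromosuccinimide, O=C1CCC(=O)N1Br
Why: Electrophilic aromatic bromination of the phenol should occur at C4, which is para to the hydroxyl, ortho to the neighbouring methoxy group and the only strongly activated position still bearing hydrogen, while acid-free NBS at low temperature limits ipso attack at the silylated carbon.

Step 5
Reactants: 8 4-bromo-2,3-dimethoxy-6-(trimethylsilyl)phenol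
Product: 9 4-bromo-2,3-dimethoxy-6-(trimethylsilyl)phenyl trifluoromethanesulfonate
Conditions: Tf2O, pyridine, CH2Cl2, 0 °C
Reagents that add atoms: trifluoromethanesulfonic anhydride, O=S(=O)(OS(=O)(=O)C(F)(F)F)C(F)(F)F
Why: O-Sulfonylation of the phenol with triflic anhydride and pyridine (triflation) is routine for ortho-silyl phenols that also carry an ortho alkoxy group.

Step 6
Reactants: 9 4-bromo-2,3-dimethoxy-6-(trimethylsilyl)phenyl trifluoromethanesulfonate; 10 tert-butyl isocyanide; 11 3-bromo-4-methoxybenzaldehyde
Product: 13 racemic N-tert-butyl-6-bromo-3-(3-bromo-4-methoxyphenyl)-4,5-dimethoxy-3H-isobenzofuran-1-imine, via aryne 12 (not isolated)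
Conditions: KF, 18-crown-6, THF, 0 °C to rt (10 and 11 in slight excess)
Reagents that add atoms: none
Why: Fluoride attacks silicon and the ortho triflate departs to give aryne 12; the isocyanide carbon adds to C1, the aryl anion left on C2 adds to the aldehyde carbonyl, and the resulting alkoxide attacks the nitrilium carbon. This is the established three-component coupling of arynes, isocyanides and aldehydes to 1-imino-1,3-dihydroisobenzofurans, applied here to a new aryne. The five-membered ring closes by 5-exo-dig attack of the alkoxide oxygen on the nitrilium triple bond. The new sp3 carbon C8 has no controlling element and forms as a racemate, which is acceptable because step 8 turns it into CH2. The step needs regioselective isocyanide attack at C1, and the C3 methoxy group should secure it: its inductive pull makes C2 the better site for negative charge and distorts the aryne so that C1 is the flatter, more electrophilic terminus. The two C–Br bonds should not be at risk, since only fluoride, a neutral isocyanide and short-lived aryl anions that are trapped at once are involved.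

Step 7
Reactants: 13 racemic N-tert-butyl-6-bromo-3-(3-bromo-4-methoxyphenyl)-4,5-dimethoxy-3H-isobenzofuran-1-imine
Product: 14 racemic 6-bromo-3-(3-bromo-4-methoxyphenyl)-4,5-dimethoxy-2-benzofuran-1(3H)-one
Conditions: 1 M HCl, THF, rt
Reagents that add atoms: water, O
Why: Acid-catalysed hydrolysis of the cyclic imidate: water adds to the protonated C=N and the tetrahedral intermediate expels tert-butylamine to leave the five-membered lactone, while dilute acid at room temperature avoids ionisation of the doubly benzylic C–O bond.

Step 8
Reactants: 14 racemic 6-bromo-3-(3-bromo-4-methoxyphenyl)-4,5-dimethoxy-2-benzofuran-1(3H)-one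
Product: 15 5-bromo-2-[(3-bromo-4-methoxyphenyl)methyl]-3,4-dimethoxybenzoic acid
Conditions: Et3SiH, TFA, 50 °C
Reagents that add atoms: none
Why: Ionic hydrogenation: protonation of the lactone lets the doubly benzylic C–O bond ionise to a diarylmethyl cation stabilised by the para-methoxy group of ring B, and hydride transfer from Et3SiH should give the diarylmethane and the free carboxylic acid, removing the stereocentre.

Step 9
Reactants: 15 5-bromo-2-[(3-bromo-4-methoxyphenyl)methyl]-3,4-dimethoxybenzoic acid
Product: 16 {5-bromo-2-[(3-bromo-4-methoxyphenyl)methyl]-3,4-dimethoxyphenyl}methanol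
Conditions: BH3·THF, THF, 0 °C to rt; MeOH quench
Reagents that add atoms: none
Why: Borane reduces the carboxylic acid through an acyloxyborane (chemoselective carboxylic acid reduction) and should leave aryl bromides, aryl ethers and the diarylmethane untouched.

Step 10
Reactants: 16 {5-bromo-2-[(3-bromo-4-methoxyphenyl)methyl]-3,4-dimethoxyphenyl}methanol
Product: 18 6-bromo-3-[(3-bromo-4-hydroxyphenyl)methyl]-4-(hydroxymethyl)benzene-1,2-diol, via benzylic bromide 17 (not isolated)
Conditions: BBr3, CH2Cl2, −78 to 0 °C, dilute; ice-water; then acetone/H2O, NaHCO3, rt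
Reagents that add atoms: boron tribromide, BrB(Br)Br (benzylic bromine of 17 only); water, O (hydroxyl oxygen of the CH2OH group of 18)
Why: BBr3 cleaves the three aryl methyl ethers by Lewis acid complexation and bromide attack on methyl (ether demethylation) and converts the benzylic alcohol into bromide 17, whose solvolysis in buffered aqueous acetone through a para-quinone methide should restore the hydroxymethyl group.

Compound list
1 | 2,3-dimethoxyphenol | COc1cccc(O)c1OC | starting material
2 | 2,3-dimethoxyphenyl N-isopropylcarbamate | COc1cccc(OC(=O)NC(C)C)c1OC | intermediate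
3 | 2,3-dimethoxyphenyl N-(tert-butyldimethylsilyl)-N-isopropylcarbamate (not isolated) | COc1cccc(OC(=O)N(C(C)C)[Si](C)(C)C(C)(C)C)c1OC | intermediate
4 | 6-lithio-2,3-dimethoxyphenyl N-(tert-butyldimethylsilyl)-N-isopropylcarbamate (not isolated) | [Li]c1ccc(OC)c(OC)c1OC(=O)N(C(C)C)[Si](C)(C)C(C)(C)C | intermediate
5 | 2,3-dimethoxy-6-(trimethylsilyl)phenyl N-(tert-butyldimethylsilyl)-N-isopropylcarbamate (not isolated) | COc1ccc([Si](C)(C)C)c(OC(=O)N(C(C)C)[Si](C)(C)C(C)(C)C)c1OC | intermediate
6 | 2,3-dimethoxy-6-(trimethylsilyl)phenyl N-isopropylcarbamate | COc1ccc([Si](C)(C)C)c(OC(=O)NC(C)C)c1OC | intermediate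
7 | 2,3-dimethoxy-6-(trimethylsilyl)phenol | COc1ccc([Si](C)(C)C)c(O)c1OC | intermediate
8 | 4-bromo-2,3-dimethoxy-6-(trimethylsilyl)phenol | COc1c(Br)cc([Si](C)(C)C)c(O)c1OC | intermediate
9 | 4-bromo-2,3-dimethoxy-6-(trimethylsilyl)phenyl trifluoromethanesulfonate | COc1c(Br)cc([Si](C)(C)C)c(OS(=O)(=O)C(F)(F)F)c1OC | intermediate
10 | tert-butyl isocyanide | [C-]#[N+]C(C)(C)C | starting material
11 | 3-bromo-4-methoxybenzaldehyde | COc1ccc(C=O)cc1Br | starting material
12 | 5-bromo-3,4-dimethoxybenzyne (aryne, not isolated) | COC1=C(OC)C#CC=C1Br | intermediate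
13 | racemic N-tert-butyl-6-bromo-3-(3-bromo-4-methoxyphenyl)-4,5-dimethoxy-3H-isobenzofuran-1-imine | COc1ccc(cc1Br)C1OC(=NC(C)(C)C)c2cc(Br)c(OC)c(OC)c12 | intermediate
14 | racemic 6-bromo-3-(3-bromo-4-methoxyphenyl)-4,5-dimethoxy-2-benzofuran-1(3H)-one | COc1ccc(cc1Br)C1OC(=O)c2cc(Br)c(OC)c(OC)c12 | intermediate
15 | 5-bromo-2-[(3-bromo-4-methoxyphenyl)methyl]-3,4-dimethoxybenzoic acid | COc1ccc(Cc2c(C(=O)O)cc(Br)c(OC)c2OC)cc1Br | intermediate
16 | {5-bromo-2-[(3-bromo-4-methoxyphenyl)methyl]-3,4-dimethoxyphenyl}methanol | COc1ccc(Cc2c(CO)cc(Br)c(OC)c2OC)cc1Br | intermediate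
17 | 6-bromo-4-(bromomethyl)-3-[(3-bromo-4-hydroxyphenyl)methyl]benzene-1,2-diol (not isolated) | BrCc1cc(Br)c(O)c(O)c1Cc1ccc(O)c(Br)c1 | intermediate
18 | 6-bromo-3-[(3-bromo-4-hydroxyphenyl)methyl]-4-(hydroxymethyl)benzene-1,2-diol | OCc1cc(Br)c(O)c(O)c1Cc1ccc(O)c(Br)c1 | target

Total step count: 10
Longest linear sequence: 10 steps, from 1 to 18; compounds 10 and 11 are purchased and enter at step 6.

Steps most likely to fail

1. Step 6 (key step). The aryl anion on C2 sits between the methoxy group and the nitrilium-bearing carbon. It may be protonated, or may add a second isocyanide, faster than it adds to the electron-rich aldehyde, and some loss of regiocontrol is conceivable. The fallback builds the same two ring-A bonds stepwise through halogen–magnesium exchange. Starting from 9, CsF and I2 in MeCN would generate aryne 12 and trap it as 1-bromo-4,5-diiodo-2,3-dimethoxybenzene F1. With iPrMgCl·LiCl at −78 °C the iodine lying between the methoxy group and the second iodine should exchange first, because the arylmagnesium formed there is stabilised by two electronegative ortho substituents and by chelation. The reaction is kept cold so that the ortho-iodo Grignard does not eliminate, and addition of 11 would give racemic (4-bromo-6-iodo-2,3-dimethoxyphenyl)(3-bromo-4-methoxyphenyl)methanol F2. A second iodine–magnesium exchange on F2 (excess iPrMgCl·LiCl, −40 °C, the C–Br bonds exchanging far more slowly), a CO2 quench and acidic work-up would lactonise directly to phthalide 14, where the main route continues.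

2. Step 4. Electrophilic attack at the silicon-bearing carbon (ipso-bromodesilylation), which is ortho to the hydroxyl and para to a methoxy group, may compete with C–H bromination, and traces of acid may cause protodesilylation. The fallback replaces electrophilic substitution by sterically governed C–H borylation and halodeboronation. From 7, triflation under the conditions of step 5 would give 2,3-dimethoxy-6-(trimethylsilyl)phenyl trifluoromethanesulfonate F3. Borylation with B2pin2, [Ir(OMe)(cod)]2 and 4,4'-di-tert-butyl-2,2'-bipyridine should occur at the only C–H bond not adjacent to the bulky silyl group. This would give 2,3-dimethoxy-4-(4,4,5,5-tetramethyl-1,3,2-dioxaborolan-2-yl)-6-(trimethylsilyl)phenyl trifluoromethanesulfonate F4. CuBr2 in aqueous methanol would then exchange the boronate for bromine and return to 9.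

3. Step 10. Under the Lewis acid the ionisable benzylic position may alkylate an electron-rich ring of a second molecule (oligomerisation), or hydrolysis of the benzylic bromide may stay incomplete. The fallback demethylates before any benzylic leaving group exists. From 15, BBr3 would give 5-bromo-2-[(3-bromo-4-hydroxyphenyl)methyl]-3,4-dihydroxybenzoic acid F5. Excess BH3·THF at 0 °C to rt would then reduce the carboxylic acid while the phenols are borylated in situ and released on methanolic work-up, arriving at 18 directly.

Further compounds
F1 | step 6 | 1-bromo-4,5-diiodo-2,3-dimethoxybenzene | COc1c(I)c(I)cc(Br)c1OC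
F2 | step 6 | racemic (4-bromo-6-iodo-2,3-dimethoxyphenyl)(3-bromo-4-methoxyphenyl)methanol | COc1ccc(cc1Br)C(O)c1c(I)cc(Br)c(OC)c1OC
F3 | step 4 | 2,3-dimethoxy-6-(trimethylsilyl)phenyl trifluoromethanesulfonate | COc1ccc([Si](C)(C)C)c(OS(=O)(=O)C(F)(F)F)c1OC
F4 | step 4 | 2,3-dimethoxy-4-(4,4,5,5-tetramethyl-1,3,2-dioxaborolan-2-yl)-6-(trimethylsilyl)phenyl trifluoromethanesulfonate | COc1c(B2OC(C)(C)C(C)(C)O2)cc([Si](C)(C)C)c(OS(=O)(=O)C(F)(F)F)c1OC
F5 | step 10 | 5-bromo-2-[(3-bromo-4-hydroxyphenyl)methyl]-3,4-dihydroxybenzoic acid | O=C(O)c1cc(Br)c(O)c(O)c1Cc1ccc(O)c(Br)c1
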